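**Retrosynthetic overview**
1. Ester C–O bond: the target comes from hexatriacontanoyl chloride and tyrosol carried as its phenolic benzyl ether, with hydrogenolysis last.
2. The C36 acid comes from 15-oxohexatriacontanoic acid (Wolff–Kishner), which comes from a β-keto diester by acid hydrolysis and decarboxylation.
3. Key C15–C16 bond: crossed Claisen condensation of the lithium enolate of methyl docosanoate (C22) with methyl 15-chloro-15-oxopentadecanoate (C15).
4. The C15 acyl donor comes from ω-pentadecalactone by methanolysis, Jones oxidation and chlorination.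
5. No ring is built: the benzene ring is bought with tyrosol, and the only ring event is opening of the 16-membered lactone in the first step.

Assumption: the target has no stereocentre (it is achiral), so there is no enantiomer to control; the acyl chain is read as n-hexatriacontanoyl (36 carbons including C=O).

**Step 1**
Reactants: 1 ω-pentadecalactone (oxacyclohexadecan-2-one)
Product: 2 methyl 15-hydroxypentadecanoate
Conditions: MeOH (solvent), H2SO4 (cat.), reflux, 12 h
Reagents that add atoms: methanol, CO
Why: Acid-catalysed transesterification (methanolysis) in a large excess of methanol drives the macrolactone fully to the open-chain hydroxy ester; no stereocentre is involved.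

**Step 2**
Reactants: 2 methyl 15-hydroxypentadecanoate
Product: 3 15-methoxy-15-oxopentadecanoic acid (monomethyl pentadecanedioate)
Conditions: Jones reagent (CrO3, H2SO4, H2O), acetone, 0 °C to rt, 2 h; i-PrOH quench
Reagents that add atoms: water, O (as aqueous chromic acid made from chromium trioxide, O=[Cr](=O)=O)
Why: Jones oxidation takes the primary alcohol through the aldehyde hydrate to the acid while the methyl ester is inert, giving a cleanly differentiated C15 diacid half-ester.

**Step 3**
Reactants: 3 15-methoxy-15-oxopentadecanoic acid
Product: 4 methyl 15-chloro-15-oxopentadecanoate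
Conditions: (COCl)2 (1.5 equiv), DMF (cat.), CH2Cl2, 0 °C to rt, 2 h; evaporate, use crude
Reagents that add atoms: oxalyl chloride, ClC(=O)C(=O)Cl
Why: Vilsmeier-catalysed acid chloride formation is quantitative for a simple aliphatic acid and leaves the remote methyl ester untouched.

**Step 4**
Reactants: 5 methyl docosanoate (methyl behenate, 2.1 equiv); 4 methyl 15-chloro-15-oxopentadecanoate (1.0 equiv)
Product: 8 racemic dimethyl 2-icosyl-3-oxoheptadecanedioate, via lithium ester enolate 6 (not isolated), via lithium keto ester enolate 7 (not isolated)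
Conditions: LDA (commercial solution, 2.1 equiv), THF, −78 °C, 5 added dropwise as a dilute THF solution, 45 min; then 4 in THF, −78 to −20 °C; sat. aq NH4Cl
Reagents that add atoms: none
Why: Crossed Claisen condensation by C-acylation of a preformed lithium ester enolate: the acid chloride is far more electrophilic than either methyl ester, and the second equivalent of enolate deprotonates the β-keto ester so it is not attacked again. The new C2 stereocentre is racemic and is erased in step 5.

**Step 5**
Reactants: 8 dimethyl 2-icosyl-3-oxoheptadecanedioate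
Product: 10 15-oxohexatriacontanoic acid, via keto diacid 9 (not isolated)
Conditions: AcOH/conc. HCl/H2O (4:2:1), reflux, 24 h; cool, filter, recrystallise
Reagents that add atoms: water, O
Why: Acid-catalysed hydrolysis of both methyl esters followed by thermal decarboxylation of the β-keto acid (ketonic cleavage); acidic conditions avoid the retro-Claisen cleavage that hydroxide can cause.

**Step 6**
Reactants: 10 15-oxohexatriacontanoic acid
Product: 12 hexatriacontanoic acid, via potassium hydrazone carboxylate 11 (not isolated)
Conditions: N2H4·H2O (4 equiv), KOH (5 equiv), diethylene glycol, 130 °C, 2 h; distil to 200 °C, 5 h; then aq. HCl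
Reagents that add atoms: none
Why: Wolff–Kishner reduction in the Huang–Minlon modification, the classical deoxygenation of long-chain keto acids; the carboxylate is inert and the potassium soap is soluble in hot glycol.

**Step 7**
Reactants: 12 hexatriacontanoic acid
Product: 13 hexatriacontanoyl chloride
Conditions: SOCl2 (excess), DMF (cat.), toluene, 75 °C, 3 h; evaporate, use crude
Reagents that add atoms: thionyl chloride, O=S(Cl)Cl
Why: Acid chloride formation in hot toluene overcomes the poor solubility of the C36 acid and gives a soluble, highly reactive acyl donor.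

**Step 8**
Reactants: 14 tyrosol (4-(2-hydroxyethyl)phenol)
Product: 15 2-[4-(benzyloxy)phenyl]ethan-1-ol
Conditions: BnBr (1.05 equiv), K2CO3 (1.5 equiv), acetone, reflux, 12 h
Reagents that add atoms: benzyl bromide, BrCc1ccccc1
Why: Williamson ether synthesis: K2CO3 deprotonates only the phenol (pKa about 10, against about 16 for the alcohol), so benzylation is selective for the phenolic oxygen.

**Step 9**
Reactants: 13 hexatriacontanoyl chloride; 15 2-[4-(benzyloxy)phenyl]ethan-1-ol (1.2 equiv)
Product: 16 2-[4-(benzyloxy)phenyl]ethyl hexatriacontanoate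
Conditions: pyridine (3 equiv), DMAP (0.1 equiv), toluene, 60 °C, 6 h
Reagents that add atoms: none
Why: DMAP-catalysed acylation of a primary alcohol by an acid chloride; with the phenol masked, the aliphatic OH is the only nucleophile.

**Step 10**
Reactants: 16 2-[4-(benzyloxy)phenyl]ethyl hexatriacontanoate
Product: 17 2-(4-hydroxyphenyl)ethyl hexatriacontanoate (target)
Conditions: H2 (1 atm), 10% Pd/C, THF/EtOAc (1:1), 45 °C
Reagents that add atoms: none
Why: Catalytic hydrogenolysis cleaves the benzyl aryl ether only; the homobenzylic alkyl ester is not a benzylic C–O bond and survives.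

**Compound list**
1 | ω-pentadecalactone (oxacyclohexadecan-2-one) | O=C1CCCCCCCCCCCCCCO1 | starting material
2 | methyl 15-hydroxypentadecanoate | COC(=O)CCCCCCCCCCCCCCO | intermediate
3 | 15-methoxy-15-oxopentadecanoic acid | COC(=O)CCCCCCCCCCCCCC(=O)O | intermediate
4 | methyl 15-chloro-15-oxopentadecanoate | COC(=O)CCCCCCCCCCCCCC(=O)Cl | intermediate
5 | methyl docosanoate | CCCCCCCCCCCCCCCCCCCCCC(=O)OC | starting material
6 | lithium 1-methoxydocos-1-en-1-olate (enolate of 5; E/Z not controlled, immaterial) | CCCCCCCCCCCCCCCCCCCCC=C(OC)O[Li] | intermediate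
7 | lithium enolate of 8 (geometry immaterial) | CCCCCCCCCCCCCCCCCCCCC(C(=O)OC)=C(O[Li])CCCCCCCCCCCCCC(=O)OC | intermediate
8 | dimethyl 2-icosyl-3-oxoheptadecanedioate (racemic) | CCCCCCCCCCCCCCCCCCCCC(C(=O)OC)C(=O)CCCCCCCCCCCCCC(=O)OC | intermediate
9 | 2-icosyl-3-oxoheptadecanedioic acid (racemic) | CCCCCCCCCCCCCCCCCCCCC(C(=O)O)C(=O)CCCCCCCCCCCCCC(=O)O | intermediate
10 | 15-oxohexatriacontanoic acid | CCCCCCCCCCCCCCCCCCCCCC(=O)CCCCCCCCCCCCCC(=O)O | intermediate
11 | potassium 15-hydrazinylidenehexatriacontanoate | CCCCCCCCCCCCCCCCCCCCCC(=NN)CCCCCCCCCCCCCC(=O)[O-].[K+] | intermediate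
12 | hexatriacontanoic acid | CCCCCCCCCCCCCCCCCCCCCCCCCCCCCCCCCCCC(=O)O | intermediate
13 | hexatriacontanoyl chloride | CCCCCCCCCCCCCCCCCCCCCCCCCCCCCCCCCCCC(=O)Cl | intermediate
14 | tyrosol (4-(2-hydroxyethyl)phenol) | OCCc1ccc(O)cc1 | starting material
15 | 2-[4-(benzyloxy)phenyl]ethan-1-ol | OCCc1ccc(OCc2ccccc2)cc1 | intermediate
16 | 2-[4-(benzyloxy)phenyl]ethyl hexatriacontanoate | CCCCCCCCCCCCCCCCCCCCCCCCCCCCCCCCCCCC(=O)OCCc1ccc(OCc2ccccc2)cc1 | intermediate
17 | 2-(4-hydroxyphenyl)ethyl hexatriacontanoate | CCCCCCCCCCCCCCCCCCCCCCCCCCCCCCCCCCCC(=O)OCCc1ccc(O)cc1 | target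

**Totals**
Total step count: 10. Longest linear sequence: 9 steps (1 → 2 → 3 → 4 → 8 → 10 → 12 → 13 → 16 → 17; step 8 is a one-step side branch).

**Three steps most likely to fail**

Step 4 (crossed Claisen). The C22 ester and its enolate may be poorly soluble at −78 °C, and O-acylation or self-condensation can lower the yield. The fallback reverses the roles of the two fragments and sets out from compound 2. The alcohol is silylated (TBSCl, imidazole, DMF) to methyl 15-[(tert-butyldimethylsilyl)oxy]pentadecanoate F1, a low-melting ester that stays dissolved at −78 °C. LDA in THF converts it into its lithium ester enolate F2. Two equivalents of this are acylated with commercial docosanoyl chloride F3, which gives the lithium keto ester enolate F4 and, after NH4Cl, methyl 2-{13-[(tert-butyldimethylsilyl)oxy]tridecyl}-3-oxotetracosanoate F5. Aqueous H2SO4/dioxane at reflux hydrolyses, decarboxylates and desilylates it to 1-hydroxyhexatriacontan-15-one F6. Jones oxidation of that alcohol (acetone/THF, 40 °C) comes back to the route at compound 10.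

Step 5 (double hydrolysis and decarboxylation). The waxy diester may hydrolyse slowly or incompletely in aqueous acid. The fallback sets out from compound 8 and uses a Krapcho dealkoxycarbonylation (LiCl, H2O, DMSO, 150 °C). Chloride dealkylates only the activated β-keto ester, which then loses CO2, giving methyl 15-oxohexatriacontanoate F7. This ester is put directly into the step 6 conditions, where KOH saponifies the remote ester on the way to hydrazone 11, and the route is rejoined at compound 12.

Step 10 (hydrogenolysis). The C36 ester is sparingly soluble and may coat the catalyst, so debenzylation can stall. The fallback drops the protecting group and sets out from compounds 13 and 14. Unprotected tyrosol (3 equiv) is acylated with the acid chloride in THF/toluene at 50 °C without base. The neutral phenol is a much poorer nucleophile than the primary alcohol, so only the aliphatic ester forms, and the excess tyrosol is washed out with water. This comes back to the route at compound 17 and makes no new compound (F0).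

**Further compounds**
F1 | step 4 | methyl 15-[(tert-butyldimethylsilyl)oxy]pentadecanoate | COC(=O)CCCCCCCCCCCCCCO[Si](C)(C)C(C)(C)C
F2 | step 4 | lithium ester enolate of F1 (geometry immaterial) | COC(O[Li])=CCCCCCCCCCCCCCO[Si](C)(C)C(C)(C)C
F3 | step 4 | docosanoyl chloride | CCCCCCCCCCCCCCCCCCCCCC(=O)Cl
F4 | step 4 | lithium keto ester enolate of F5 (geometry immaterial) | CCCCCCCCCCCCCCCCCCCCCC(O[Li])=C(C(=O)OC)CCCCCCCCCCCCCO[Si](C)(C)C(C)(C)C
F5 | step 4 | methyl 2-{13-[(tert-butyldimethylsilyl)oxy]tridecyl}-3-oxotetracosanoate (racemic) | CCCCCCCCCCCCCCCCCCCCCC(=O)C(C(=O)OC)CCCCCCCCCCCCCO[Si](C)(C)C(C)(C)C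
F6 | step 4 | 1-hydroxyhexatriacontan-15-one | CCCCCCCCCCCCCCCCCCCCCC(=O)CCCCCCCCCCCCCCO
F7 | step 5 | methyl 15-oxohexatriacontanoate | CCCCCCCCCCCCCCCCCCCCCC(=O)CCCCCCCCCCCCCC(=O)OC
F0 | step 10 | none | none
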